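**Retrosynthetic overview**
1. Target numbering for 19: C1 and C3 are ketones, C2 is the diprenyl carbon, C4 bears the acyl group, C5 is the enol carbon, C6 is the carbinol. 19 ⇒ 17: the enolised triketone (C3, C4, C5 and the isobutyryl carbonyl) is carried as a 3-isopropylisoxazole fused at C4–C5. It is released at the end by N–O cleavage and hydrolysis.
2. 17 ⇒ achiral keto-aldehyde 16 by cutting the acyloin bond C6–C1. A chiral carbene reverses the polarity of the formyl carbon (future C1), so two electrophilic carbonyl carbons are joined. This one redox-neutral isomerisation closes the carbocycle, creates the tertiary alcohol next to the ketone and sets the only stereocentre.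
3. Enabling feature: C1 lies between carbinol C6 and the fully substituted C2, so the aldehyde has no α-hydrogen. The isoxazole ring holds the two acyl arms on its neighbouring atoms C4 and C5, removes the acidic triketone proton and activates the ketone on its C5.
4. 16 ⇒ isoxazole ester 8 + acetonitrile + two prenyl bromides (acylation, double alkylation, reduction, oxidation); 8 ⇒ nitrile oxide 7 + alkynoate 4; 4 ⇒ methyl propiolate + 4-methylpent-3-enal.
5. Ring order: isoxazole (temporary, step 4), six-membered carbocycle (step 9), isoxazole opened again (steps 10 and 11).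

Key step: step 9

Assumption: the antipode of the triazolium salt named in step 9 is assigned from the usual shielding model of aminoindanol-derived carbenes; both antipodes are commercial, and the mirror-image salt is used if the model points the wrong way.

**Step 1**
Reactants: 1 4-methylpent-3-en-1-ol
Product: 2 4-methylpent-3-enal
Conditions: Dess–Martin periodinane (1.1 equiv), NaHCO3 (4 equiv), CH2Cl2, 0 °C; short silica plug, used at once as a solution
Reagents that add atoms: none
Why: Dess–Martin oxidation of a primary alcohol stops at the aldehyde, and the bicarbonate buffer keeps the β,γ-double bond from moving into conjugation.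

**Step 2**
Reactants: 2 4-methylpent-3-enal; 3 methyl propiolate
Product: 4 methyl 4-hydroxy-7-methyloct-6-en-2-ynoate (racemic)
Conditions: 3, LiN(i-Pr)2 (1.05 equiv), THF, −78 °C; then 2, −78 °C; AcOH quench at −78 °C
Reagents that add atoms: none
Why: Acetylide addition of deprotonated 3 to the aldehyde is faster at low temperature than enolisation of 2, and the new carbinol centre is formed racemic and is erased in step 8.

**Step 3**
Reactants: 5 2-methylpropanal oxime
Product: 6 N-hydroxy-2-methylpropanimidoyl chloride
Conditions: N-chlorosuccinimide (1.05 equiv), DMF, 25 °C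
Reagents that add atoms: N-chlorosuccinimide, O=C1CCC(=O)N1Cl
Why: Electrophilic chlorination of an aldoxime is the standard entry to a hydroximoyl chloride, the storable precursor of the nitrile oxide.

**Step 4**
Reactants: 4 methyl 4-hydroxy-7-methyloct-6-en-2-ynoate; 6 N-hydroxy-2-methylpropanimidoyl chloride
Product: 8 methyl 5-(1-hydroxy-4-methylpent-3-en-1-yl)-3-(propan-2-yl)-1,2-oxazole-4-carboxylate (racemic), via nitrile oxide 7 (not isolated)
Conditions: 6 (2 equiv, in portions), NaHCO3 (4 equiv), EtOAc, 25 °C
Reagents that add atoms: none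
Why: Mild dehydrochlorination gives 7, whose 1,3-dipolar cycloaddition to a 3-substituted propiolate bonds the dipole carbon to the ester-bearing alkyne carbon, so the ester ends on C4 and the carbinol chain on C5 of the isoxazole, while the trisubstituted alkene is a far poorer dipolarophile and the weak solid base avoids isomerisation of the hydroxy alkynoate.

**Step 5**
Reactants: 8 methyl 5-(1-hydroxy-4-methylpent-3-en-1-yl)-3-(propan-2-yl)-1,2-oxazole-4-carboxylate; 9 acetonitrile
Product: 10 3-[5-(1-hydroxy-4-methylpent-3-en-1-yl)-3-(propan-2-yl)-1,2-oxazol-4-yl]-3-oxopropanenitrile (racemic)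
Conditions: 9 (4 equiv), n-BuLi (3.8 equiv), THF, −78 °C; then 8, −78 to 0 °C; AcOH quench
Reagents that add atoms: none
Why: Claisen-type acylation of the small nitrile anion by the ester is driven by deprotonation of the β-ketonitrile formed, and the excess base carries the free hydroxyl through as its alkoxide.

**Step 6**
Reactants: 10 3-[5-(1-hydroxy-4-methylpent-3-en-1-yl)-3-(propan-2-yl)-1,2-oxazol-4-yl]-3-oxopropanenitrile; 11 prenyl bromide (1-bromo-3-methylbut-2-ene)
Product: 13 2-{[5-(1-hydroxy-4-methylpent-3-en-1-yl)-3-(propan-2-yl)-1,2-oxazol-4-yl]carbonyl}-5-methyl-2-(3-methylbut-2-en-1-yl)hex-4-enenitrile (racemic), via monoprenyl ketonitrile 12 (not isolated)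
Conditions: 11 (2.4 equiv), K2CO3 (3 equiv), DMF, 25 to 45 °C
Reagents that add atoms: none
Why: Twofold active-methylene C-alkylation (SN2 at the primary allylic bromide) of the soft β-ketonitrile anion builds the quaternary carbon, and carbonate is too weak a base to alkylate the secondary alcohol.

**Step 7**
Reactants: 13 2-{[5-(1-hydroxy-4-methylpent-3-en-1-yl)-3-(propan-2-yl)-1,2-oxazol-4-yl]carbonyl}-5-methyl-2-(3-methylbut-2-en-1-yl)hex-4-enenitrile
Product: 15 2-{hydroxy[5-(1-hydroxy-4-methylpent-3-en-1-yl)-3-(propan-2-yl)-1,2-oxazol-4-yl]methyl}-5-methyl-2-(3-methylbut-2-en-1-yl)hex-4-enal (mixture of diastereomers), via aldimine 14 (not isolated)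
Conditions: i-Bu2AlH (4.5 equiv), toluene, −78 to −20 °C; then 1 M aq. HCl, 0 °C
Reagents that add atoms: water, O
Why: Nitrile-to-aldehyde reduction stops at the N-aluminated aldimine, which is hydrolysed on work-up, the ketone is reduced along the way, and its new carbinol centre is unselective but is erased in step 8.

**Step 8**
Reactants: 15 2-{hydroxy[5-(1-hydroxy-4-methylpent-3-en-1-yl)-3-(propan-2-yl)-1,2-oxazol-4-yl]methyl}-5-methyl-2-(3-methylbut-2-en-1-yl)hex-4-enal
Product: 16 5-methyl-2-(3-methylbut-2-en-1-yl)-2-{[5-(4-methylpent-3-enoyl)-3-(propan-2-yl)-1,2-oxazol-4-yl]carbonyl}hex-4-enal (achiral)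
Conditions: Dess–Martin periodinane (3 equiv), CH2Cl2, 0 to 25 °C
Reagents that add atoms: none
Why: Twofold Dess–Martin oxidation of the two secondary alcohols runs under non-basic conditions, so neither retro-aldol cleavage nor deformylation of the quaternary β-keto aldehyde nor alkene migration is triggered, and the aldehyde is left untouched.

**Step 9**
Reactants: 16 5-methyl-2-(3-methylbut-2-en-1-yl)-2-{[5-(4-methylpent-3-enoyl)-3-(propan-2-yl)-1,2-oxazol-4-yl]carbonyl}hex-4-enal
Product: 17 (7R)-7-hydroxy-5,5,7-tris(3-methylbut-2-en-1-yl)-3-(propan-2-yl)-1,2-benzoxazole-4,6(5H,7H)-dione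
Conditions: (5aR,10bS)-2-(pentafluorophenyl)-5a,10b-dihydro-4H,6H-indeno[2,1-b][1,2,4]triazolo[4,3-d][1,4]oxazin-2-ium tetrafluoroborate (15 mol %), i-Pr2NEt (15 mol %), 4 Å molecular sieves, toluene, 25 to 40 °C, argon
Reagents that add atoms: none
Why: The triazolylidene released by the amine adds to the only formyl group of 16, a proton shift turns the formyl carbon into a nucleophilic enaminol (acyl anion equivalent) that attacks the ketone carbon on C5 of the isoxazole, and proton transfer with loss of the carbene gives the α-ketol. This is the carbene-catalysed enantioselective intramolecular crossed aldehyde–ketone benzoin reaction, known for keto-aldehydes that close six-membered rings onto aryl and isoxazolyl ketones. The six-membered carbocycle closes in a 6-(enolexo)-exo-trig mode between two acyl arms that the isoxazole holds on neighbouring ring atoms. The new carbinol centre is controlled by the catalyst: the indane wall blocks one face of the enaminol, its O–H binds the ketone oxygen, and the tether should leave only the Si face of the ketone open, which gives (7R). Chemoselectivity rests on the substrate: the aldehyde has no α-hydrogen (no aldol donor, no enal), attack on the other ketone would need a three-membered ring and an aldol from the ketone CH2 a seven-membered ring, and the acidic triketone is masked so it cannot protonate the carbene. A weak amine base and an alcohol-free medium should keep the β,γ-enone out of conjugation and leave deformylation of the β-keto aldehyde without an acceptor for the formyl group.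

**Step 10**
Reactants: 17 (7R)-7-hydroxy-5,5,7-tris(3-methylbut-2-en-1-yl)-3-(propan-2-yl)-1,2-benzoxazole-4,6(5H,7H)-dione
Product: 18 (4S)-2-(1-amino-2-methylpropylidene)-4-hydroxy-4,6,6-tris(3-methylbut-2-en-1-yl)cyclohexane-1,3,5-trione
Conditions: Mo(CO)6 (1 equiv), MeCN–H2O (15:1), 80 °C
Reagents that add atoms: none
Why: Reductive isoxazole opening by zerovalent molybdenum cleaves only the weak N–O bond and leaves alkenes, ketones and the tertiary alcohol alone; the stereocentre is not touched, and its descriptor changes only because the ranking of its neighbours changes.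

**Step 11**
Reactants: 18 (4S)-2-(1-amino-2-methylpropylidene)-4-hydroxy-4,6,6-tris(3-methylbut-2-en-1-yl)cyclohexane-1,3,5-trione
Product: 19 (6R)-5,6-dihydroxy-4-(2-methylpropanoyl)-2,2,6-tris(3-methylbut-2-en-1-yl)cyclohex-4-ene-1,3-dione
Conditions: 1 M aq. HCl, THF, 40 °C
Reagents that add atoms: water, O
Why: Acid hydrolysis of the vinylogous amide (addition of water to the protonated enaminone carbon, loss of ammonia) releases the enolised triketone, and the fully substituted carbinol carbon cannot epimerise.

**Compound list**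
1 | 4-methylpent-3-en-1-ol | CC(C)=CCCO | starting material
2 | 4-methylpent-3-enal | CC(C)=CCC=O | intermediate
3 | methyl propiolate | C#CC(=O)OC | starting material
4 | methyl 4-hydroxy-7-methyloct-6-en-2-ynoate (racemic) | COC(=O)C#CC(O)CC=C(C)C | intermediate
5 | 2-methylpropanal oxime | CC(C)C=NO | starting material
6 | N-hydroxy-2-methylpropanimidoyl chloride | CC(C)C(Cl)=NO | intermediate
7 | 2-methylpropanenitrile oxide (not isolated) | CC(C)C#[N+][O-] | intermediate
8 | methyl 5-(1-hydroxy-4-methylpent-3-en-1-yl)-3-(propan-2-yl)-1,2-oxazole-4-carboxylate (racemic) | COC(=O)c1c(C(C)C)noc1C(O)CC=C(C)C | intermediate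
9 | acetonitrile | CC#N | starting material
10 | 3-[5-(1-hydroxy-4-methylpent-3-en-1-yl)-3-(propan-2-yl)-1,2-oxazol-4-yl]-3-oxopropanenitrile (racemic) | N#CCC(=O)c1c(C(C)C)noc1C(O)CC=C(C)C | intermediate
11 | prenyl bromide (1-bromo-3-methylbut-2-ene) | CC(C)=CCBr | starting material
12 | monoprenyl ketonitrile, 2-{[5-(1-hydroxy-4-methylpent-3-en-1-yl)-3-(propan-2-yl)-1,2-oxazol-4-yl]carbonyl}-5-methylhex-4-enenitrile (not isolated) | N#CC(CC=C(C)C)C(=O)c1c(C(C)C)noc1C(O)CC=C(C)C | intermediate
13 | 2-{[5-(1-hydroxy-4-methylpent-3-en-1-yl)-3-(propan-2-yl)-1,2-oxazol-4-yl]carbonyl}-5-methyl-2-(3-methylbut-2-en-1-yl)hex-4-enenitrile (racemic) | N#CC(CC=C(C)C)(CC=C(C)C)C(=O)c1c(C(C)C)noc1C(O)CC=C(C)C | intermediate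
14 | aldimine of 15 (not isolated) | N=CC(CC=C(C)C)(CC=C(C)C)C(O)c1c(C(C)C)noc1C(O)CC=C(C)C | intermediate
15 | 2-{hydroxy[5-(1-hydroxy-4-methylpent-3-en-1-yl)-3-(propan-2-yl)-1,2-oxazol-4-yl]methyl}-5-methyl-2-(3-methylbut-2-en-1-yl)hex-4-enal (mixture of diastereomers) | O=CC(CC=C(C)C)(CC=C(C)C)C(O)c1c(C(C)C)noc1C(O)CC=C(C)C | intermediate
16 | 5-methyl-2-(3-methylbut-2-en-1-yl)-2-{[5-(4-methylpent-3-enoyl)-3-(propan-2-yl)-1,2-oxazol-4-yl]carbonyl}hex-4-enal (achiral) | O=CC(CC=C(C)C)(CC=C(C)C)C(=O)c1c(C(C)C)noc1C(=O)CC=C(C)C | intermediate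
17 | (7R)-7-hydroxy-5,5,7-tris(3-methylbut-2-en-1-yl)-3-(propan-2-yl)-1,2-benzoxazole-4,6(5H,7H)-dione | CC(C)=CCC1(CC=C(C)C)C(=O)c2c(C(C)C)noc2[C@](O)(CC=C(C)C)C1=O | intermediate
18 | (4S)-2-(1-amino-2-methylpropylidene)-4-hydroxy-4,6,6-tris(3-methylbut-2-en-1-yl)cyclohexane-1,3,5-trione (push–pull C=C, geometry mobile) | CC(C)=CCC1(CC=C(C)C)C(=O)C(=C(N)C(C)C)C(=O)[C@](O)(CC=C(C)C)C1=O | intermediate
19 | (6R)-5,6-dihydroxy-4-(2-methylpropanoyl)-2,2,6-tris(3-methylbut-2-en-1-yl)cyclohex-4-ene-1,3-dione (drawn as the C5 enol tautomer) | CC(C)=CCC1(CC=C(C)C)C(=O)C(C(=O)C(C)C)=C(O)[C@](O)(CC=C(C)C)C1=O | target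

**Step count**
Total step count: 11. Longest linear sequence: 10 (steps 1, 2 and 4 to 11; step 3 is a side branch).

**Steps most likely to fail**

Step 9. The acyl anion equivalent may form slowly at a formyl group next to a quaternary carbon. The formyl group may be transferred to the catalyst, the β,γ-double bond may drift into conjugation, or facial selectivity may be poor.
- The fallback sets out from 16 and joins the same two carbonyl carbons by electron transfer instead of carbene catalysis.
- Divalent samarium (SmI2, 2.2 equiv, t-BuOH, THF, −78 °C, short contact so that the N–O bond survives) effects a ketyl pinacol cyclisation. Chelation of both oxygens should give the racemic cis-diol F1.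
- Parikh–Doering oxidation (SO3·pyridine, DMSO, Et3N, 0 °C) of its secondary alcohol gives the racemic ketol F2.
- Preparative chromatography on a chiral stationary phase separates the enantiomers. The (7R) enantiomer is 17, where the route is rejoined.

Step 11. Hydrolysis of the strongly hydrogen-bonded vinylogous amide may be sluggish. Forcing acid invites cyclisation of prenyl groups onto the enol oxygens, and forcing base invites acyloin ring contraction.
- The fallback sets out from 18 and activates the nitrogen instead of forcing the medium.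
- Boc2O and catalytic 4-(dimethylamino)pyridine in MeCN give the N-Boc enaminone F3.
- Its carbamate nitrogen is a far better leaving group, so aqueous LiOH in THF at 0 °C should complete the addition–elimination as in the hydrolysis of N-Boc amides.
- Mild acidification then gives 19.

Step 7. Hydride delivery to the hindered nitrile may be incomplete, hydrolysis of the hindered aldimine may be slow, or the β-hydroxy aldehyde may undergo retro-aldol cleavage during work-up.
- The fallback sets out from 8 and carries the future formyl carbon as an ester.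
- Crossed Claisen condensation with the lithium enolate of tert-butyl acetate (LiN(i-Pr)2, THF, −78 to 0 °C) gives the β-keto ester F4.
- Double alkylation with 11 and K2CO3 in DMF gives the diprenyl β-keto ester F5.
- LiAlH4 in THF at 0 °C reduces ketone and ester to the triol F6.
- A threefold Swern oxidation ((COCl)2, DMSO, Et3N, CH2Cl2, −78 °C) returns to the route at 16.

**Further compounds**
F1 | step 9 | rac-(6S,7S)-6,7-dihydroxy-5,5,7-tris(3-methylbut-2-en-1-yl)-3-(propan-2-yl)-6,7-dihydro-1,2-benzoxazol-4(5H)-one (cis-diol, racemic, one enantiomer drawn) | CC(C)=CCC1(CC=C(C)C)C(=O)c2c(C(C)C)noc2[C@](O)(CC=C(C)C)[C@H]1O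
F2 | step 9 | racemic 7-hydroxy-5,5,7-tris(3-methylbut-2-en-1-yl)-3-(propan-2-yl)-1,2-benzoxazole-4,6(5H,7H)-dione | CC(C)=CCC1(CC=C(C)C)C(=O)c2c(C(C)C)noc2C(O)(CC=C(C)C)C1=O
F3 | step 11 | tert-butyl N-{1-[(3S)-3-hydroxy-3,5,5-tris(3-methylbut-2-en-1-yl)-2,4,6-trioxocyclohexylidene]-2-methylpropyl}carbamate | CC(C)=CCC1(CC=C(C)C)C(=O)C(=C(NC(=O)OC(C)(C)C)C(C)C)C(=O)[C@](O)(CC=C(C)C)C1=O
F4 | step 7 | tert-butyl 3-[5-(1-hydroxy-4-methylpent-3-en-1-yl)-3-(propan-2-yl)-1,2-oxazol-4-yl]-3-oxopropanoate (racemic) | CC(C)(C)OC(=O)CC(=O)c1c(C(C)C)noc1C(O)CC=C(C)C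
F5 | step 7 | tert-butyl 2-{[5-(1-hydroxy-4-methylpent-3-en-1-yl)-3-(propan-2-yl)-1,2-oxazol-4-yl]carbonyl}-5-methyl-2-(3-methylbut-2-en-1-yl)hex-4-enoate (racemic) | CC(C)(C)OC(=O)C(CC=C(C)C)(CC=C(C)C)C(=O)c1c(C(C)C)noc1C(O)CC=C(C)C
F6 | step 7 | 1-[5-(1-hydroxy-4-methylpent-3-en-1-yl)-3-(propan-2-yl)-1,2-oxazol-4-yl]-2,2-bis(3-methylbut-2-en-1-yl)propane-1,3-diol (mixture of diastereomers) | OCC(CC=C(C)C)(CC=C(C)C)C(O)c1c(C(C)C)noc1C(O)CC=C(C)C
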